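**Retrosynthetic overview**
1. Target 27 ⇒ ketone 25 by MeMgBr addition to the ring B ketone (sets the tertiary carbinol) and desilylation.
2. Key disconnection: the CH2–C(sp2) bond between the ethylene tether and ring C, made by a nickel-catalysed radical cross-electrophile coupling of primary iodide 15 with the tetrasubstituted enol triflate 24.
3. Ring A (oxepane) and then ring B (cyclohexanone) form in one epoxide-opening cascade of an all-R diepoxide terminated by a 2,3-dihydrofuran enol ether, which also supplies the ketone carbon and both tether carbons.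
4. The acyclic chain comes from homoprenyl bromide, lithium acetylide, Me3Al, oxirane and 2,3-dihydrofuran; a zirconium-catalysed carboalumination fixes the E alkene and one Shi epoxidation sets both epoxides.
5. Ring C is present from the start (cyclohexane-1,3-dione): methylation, Tsuji–Trost allylation with a vinyl epoxide, CBS desymmetrisation, methylation/triflation.

Assumption: ring A = oxepane, ring B = the cyclohexane fused to it, ring C = the cyclohexene; rings A/B use 1-benzoxepine numbering (C6 carries the tether, C7 the tertiary carbinol); compounds 1, 2, 4, 10, 16, 18 and all reagents are taken as commercial.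

**Step 1**
Reactants: 1 5-bromo-2-methylpent-2-ene; 2 lithium acetylide–ethylenediamine complex
Product: 3 6-methylhept-5-en-1-yne
Conditions: DMSO, 10 °C → rt
Reagents that add atoms: none
Why: SN2 alkylation of the acetylide by the primary bromide in a dipolar aprotic solvent (acetylide alkylation) gives the terminal alkyne; no stereocentre is formed.

**Step 2**
Reactants: 3 6-methylhept-5-en-1-yne; 4 oxirane
Product: 7 homogeraniol [(3E)-4,8-dimethylnona-3,7-dien-1-ol], via alkenyldimethylalane 5 (not isolated), via lithium alkenylalanate 6 (not isolated)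
Conditions: Me3Al (2 equiv), Zr(C5H5)2Cl2 (25 mol%), ClCH2CH2Cl, rt; volatiles removed in vacuo; n-BuLi (1.1 equiv), THF/hexane, −78 → 0 °C; then 4 (3 equiv), −78 °C → rt; 1 M HCl (aq.), 0 °C
Reagents that add atoms: trimethylaluminium, C[Al](C)C
Why: Negishi zirconium-catalysed carboalumination adds methyl and aluminium syn across the terminal alkyne with methyl on the internal carbon, and the alanate made with n-BuLi opens oxirane with retention at the alkenyl carbon, so the new trisubstituted alkene is E and the remote trisubstituted alkene is untouched; no stereocentre is formed.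

**Step 3**
Reactants: 7 homogeraniol
Product: 8 homogeranyl bromide [(3E)-1-bromo-4,8-dimethylnona-3,7-diene]
Conditions: CBr4, PPh3, CH2Cl2, 0 °C
Reagents that add atoms: tetrabromomethane, BrC(Br)(Br)Br
Why: Appel bromination converts the primary alcohol to the bromide under neutral conditions that leave both trisubstituted alkenes untouched.

**Step 4**
Reactants: 8 homogeranyl bromide
Product: 9 diepoxy bromide [(2R,3R)-3-(2-bromoethyl)-2-{2-[(2R)-3,3-dimethyloxiran-2-yl]ethyl}-2-methyloxirane]
Conditions: Shi ketone (D-fructose-derived, 0.6 equiv), KHSO5 (as 2KHSO5·KHSO4·K2SO4), K2CO3, Bu4NHSO4, Na2B4O7 buffer pH 10.5, MeCN/CH2(OMe)2/H2O, 0 °C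
Reagents that add atoms: potassium peroxymonosulfate, [K+].[O-]S(=O)(=O)OO
Why: Shi asymmetric epoxidation with the D-fructose-derived dioxirane epoxidises both trisubstituted alkenes through the spiro transition state that gives R-configured carbons, so the three epoxide stereocentres (later C3, C5a, C9a) are set by the catalyst.

**Step 5**
Reactants: 9 diepoxy bromide; 10 2,3-dihydrofuran
Product: 12 diepoxy dihydrofuran [5-{2-[(2R,3R)-3-{2-[(2R)-3,3-dimethyloxiran-2-yl]ethyl}-3-methyloxiran-2-yl]ethyl}-2,3-dihydrofuran], via 5-lithio-2,3-dihydrofuran 11 (not isolated)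
Conditions: 10, t-BuLi, THF, −78 → 0 °C; then 9, DMPU, −30 → 10 °C
Reagents that add atoms: none
Why: Vinylic α-lithiation of the cyclic enol ether gives an alkenyllithium whose SN2 alkylation by the primary bromide is faster than attack on the hindered trisubstituted epoxides, installing a regiodefined cyclic enol ether that carries the latent ketone carbon and the two tether carbons; no new stereocentre.

**Step 6**
Reactants: 12 diepoxy dihydrofuran
Product: 14 keto diol [(3R,5aR,6R,9aR)-3-hydroxy-6-(2-hydroxyethyl)-2,2,5a-trimethyloctahydro-1-benzoxepin-7(2H)-one], via tricyclic enol ether 13 (not isolated)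
Conditions: BF3·OEt2 (0.3 equiv), 2,6-di-tert-butyl-4-methylpyridine (0.3 equiv), CH2Cl2, −78 °C; then 0.5 M HCl (aq.), THF, 0 °C
Reagents that add atoms: water, O
Why: Proposed new method: BF3 activates the terminal epoxide, the oxygen of the neighbouring epoxide opens it 7-endo at the tertiary carbon to give a bicyclic epoxonium ion (ring A, C3 stays R), the enol ether carbon C4 of the dihydrofuran (nucleophilicity comparable to a silyl enol ether) attacks the tertiary epoxonium carbon anti to oxygen through a chair transition state (ring B; inversion at C5a and retention at C9a give the trans-fused 5aR,9aR core), the oxocarbenium ion loses a proton to enol ether 13, and aqueous acid hydrolyses 13 with protonation of C6 opposite the axial C5a methyl (equatorial, thermodynamically preferred tether, 6R); the closest known reaction types are the Lewis-acid-promoted tandem oxa-/carbacyclisation of polyepoxides terminated by a silyl enol ether and furan-terminated epoxide cyclisations.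

**Step 7**
Reactants: 14 keto diol
Product: 15 iodo ketone [(3R,5aR,6R,9aR)-3-hydroxy-6-(2-iodoethyl)-2,2,5a-trimethyloctahydro-1-benzoxepin-7(2H)-one]
Conditions: I2, PPh3, imidazole, CH2Cl2, 0 °C
Reagents that add atoms: iodine, II
Why: Appel-type iodination substitutes the unhindered primary alcohol selectively, the neopentyl-like C3 alcohol and the ketone being inert, and gives the radical precursor.

**Step 8**
Reactants: 16 cyclohexane-1,3-dione
Product: 17 2-methylcyclohexane-1,3-dione
Conditions: MeI, KOH, H2O/MeOH, 65 °C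
Reagents that add atoms: iodomethane, CI
Why: Enolate alkylation of the 1,3-dione occurs at the doubly activated C2.

**Step 9**
Reactants: 18 4-methylpenta-1,3-diene
Product: 19 3-ethenyl-2,2-dimethyloxirane (racemic)
Conditions: mCPBA, NaHCO3, CH2Cl2, 0 °C
Reagents that add atoms: 3-chloroperoxybenzoic acid, OOC(=O)c1cccc(Cl)c1
Why: Prilezhaev epoxidation takes place at the more electron-rich trisubstituted double bond; the racemic stereocentre is erased in step 10.

**Step 10**
Reactants: 17 2-methylcyclohexane-1,3-dione; 19 3-ethenyl-2,2-dimethyloxirane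
Product: 20 2-[(2E)-4-hydroxy-4-methylpent-2-en-1-yl]-2-methylcyclohexane-1,3-dione
Conditions: Pd(PPh3)4 (3 mol%), THF, 0 °C → rt
Reagents that add atoms: none
Why: Tsuji–Trost allylation under neutral conditions: zerovalent palladium opens the vinyl epoxide to a π-allyl alkoxide that deprotonates the dione, and the enolate attacks the unhindered allyl terminus (1,4-addition) to give the C-allylated E-alkene with the tertiary alcohol in place.

**Step 11**
Reactants: 20 allylated dione
Product: 21 (2R,3R)-3-hydroxy-2-[(2E)-4-hydroxy-4-methylpent-2-en-1-yl]-2-methylcyclohexan-1-one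
Conditions: (S)-2-methyl-CBS-oxazaborolidine (20 mol%), catecholborane (2.2 equiv), PhMe, −78 → −40 °C; then MeOH, aq. NaOH
Reagents that add atoms: none
Why: Corey–Bakshi–Shibata reduction desymmetrises the prochiral dione: the (S)-oxazaborolidine gives the R carbinol with the quaternary carbon as the large group, and the carbonyl that can be attacked anti to the larger pentenyl chain reacts, so the hydroxyl ends cis to that chain and the quaternary centre becomes R.

**Step 12**
Reactants: 21 hydroxy ketone
Product: 22 (2R,3R)-2-methyl-3-(triethylsilyloxy)-2-[(2E)-4-methyl-4-(triethylsilyloxy)pent-2-en-1-yl]cyclohexan-1-one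
Conditions: Et3SiOTf, 2,6-lutidine, CH2Cl2, −78 → 0 °C
Reagents that add atoms: triethylsilyl trifluoromethanesulfonate, CC[Si](CC)(CC)OS(=O)(=O)C(F)(F)F
Why: Silyl ether formation caps both hydroxyls so that the β-hydroxy ketone cannot undergo retro-aldol cleavage under the strong bases of step 13.

**Step 13**
Reactants: 22 bis(triethylsilyl) ketone
Product: 24 enol triflate [(5R,6R)-2,6-dimethyl-5-(triethylsilyloxy)-6-[(2E)-4-methyl-4-(triethylsilyloxy)pent-2-en-1-yl]cyclohex-1-en-1-yl trifluoromethanesulfonate], via 6-methyl ketone 23 (not isolated)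
Conditions: LiN(iPr)2 (1.05 equiv), THF, −78 °C, then MeI (1.0 equiv), → 0 °C; then KN(SiMe3)2 (1.3 equiv), −78 °C, PhNTf2, → 0 °C
Reagents that add atoms: iodomethane, CI; N-phenylbis(trifluoromethanesulfonimide), O=S(=O)(N(c1ccccc1)S(=O)(=O)C(F)(F)F)C(F)(F)F
Why: Only C6 is enolisable, so enolate methylation followed by deprotonation of the new methine and O-sulfonylation (enol triflate formation) gives the tetrasubstituted triflate regiospecifically, erasing the transient C6 stereocentre.

**Step 14**
Reactants: 15 iodo ketone; 24 enol triflate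
Product: 25 coupled ketone [(3R,5aR,6R,9aR)-6-{2-[(5R,6S)-2,6-dimethyl-5-(triethylsilyloxy)-6-[(2E)-4-methyl-4-(triethylsilyloxy)pent-2-en-1-yl]cyclohex-1-en-1-yl]ethyl}-3-hydroxy-2,2,5a-trimethyloctahydro-1-benzoxepin-7(2H)-one]
Conditions: NiBr2(dme) (15 mol%), 4,4′-di-tert-butyl-2,2′-bipyridine (15 mol%), Mn powder (3 equiv), NaI (0.25 equiv), DMA, 40 °C
Reagents that add atoms: none
Why: Nickel-catalysed reductive cross-electrophile coupling: zerovalent nickel adds oxidatively to the enol triflate, the primary alkyl radical formed from 15 by iodine-atom abstraction is captured at nickel, and C(sp3)–C(sp2) reductive elimination follows with Mn as terminal reductant; no stereocentre is formed and the free hydroxyl, ketone and silyl ethers are tolerated.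

**Step 15**
Reactants: 25 coupled ketone
Product: 27 target, via bis(triethylsilyl) ether 26 (not isolated)
Conditions: MeMgBr (6 equiv), THF, −40 → 0 °C; then Bu4NF, THF, rt
Reagents that add atoms: methylmagnesium bromide, C[Mg]Br
Why: Grignard 1,2-addition to the ring B ketone occurs by equatorial attack because the axial face is blocked by the 1,3-diaxial C5a methyl, giving the axial 7S tertiary alcohol cis to the tether, and fluoride then cleaves both triethylsilyl ethers (desilylation).

**Compound list**
1 | 5-bromo-2-methylpent-2-ene | CC(C)=CCCBr | starting material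
2 | lithium acetylide–ethylenediamine complex | [Li]C#C.NCCN | starting material
3 | 6-methylhept-5-en-1-yne | CC(C)=CCCC#C | intermediate
4 | oxirane | C1CO1 | starting material
5 | [(1E)-2,6-dimethylhepta-1,5-dien-1-yl]dimethylalane | CC(C)=CCC/C(C)=C/[Al](C)C | intermediate
6 | lithium butyl[(1E)-2,6-dimethylhepta-1,5-dien-1-yl]dimethylalanate | [Li+].CCCC[Al-](C)(C)/C=C(\C)CCC=C(C)C | intermediate
7 | (3E)-4,8-dimethylnona-3,7-dien-1-ol (homogeraniol) | CC(C)=CCC/C(C)=C/CCO | intermediate
8 | (3E)-1-bromo-4,8-dimethylnona-3,7-diene | CC(C)=CCC/C(C)=C/CCBr | intermediate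
9 | (2R,3R)-3-(2-bromoethyl)-2-{2-[(2R)-3,3-dimethyloxiran-2-yl]ethyl}-2-methyloxirane | BrCC[C@H]1O[C@]1(C)CC[C@H]1OC1(C)C | intermediate
10 | 2,3-dihydrofuran | C1=COCC1 | starting material
11 | 5-lithio-2,3-dihydrofuran | [Li]C1=CCCO1 | intermediate
12 | 5-{2-[(2R,3R)-3-{2-[(2R)-3,3-dimethyloxiran-2-yl]ethyl}-3-methyloxiran-2-yl]ethyl}-2,3-dihydrofuran | O1CCC=C1CC[C@H]1O[C@]1(C)CC[C@H]1OC1(C)C | intermediate
13 | tricyclic enol ether: rings A/B (3R,5aR,9aR) with a 4,5-dihydrofuran fused across C6=C7, oxygen on C7 | O1CCC2=C1CC[C@H]1OC(C)(C)[C@H](O)CC[C@]21C | intermediate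
14 | (3R,5aR,6R,9aR)-3-hydroxy-6-(2-hydroxyethyl)-2,2,5a-trimethyloctahydro-1-benzoxepin-7(2H)-one | OCC[C@@H]1[C@@]2(C)CC[C@@H](O)C(C)(C)O[C@@H]2CCC1=O | intermediate
15 | (3R,5aR,6R,9aR)-3-hydroxy-6-(2-iodoethyl)-2,2,5a-trimethyloctahydro-1-benzoxepin-7(2H)-one | ICC[C@@H]1[C@@]2(C)CC[C@@H](O)C(C)(C)O[C@@H]2CCC1=O | intermediate
16 | cyclohexane-1,3-dione | O=C1CCCC(=O)C1 | starting material
17 | 2-methylcyclohexane-1,3-dione | CC1C(=O)CCCC1=O | intermediate
18 | 4-methylpenta-1,3-diene | CC(C)=CC=C | starting material
19 | 3-ethenyl-2,2-dimethyloxirane (racemic) | CC1(C)OC1C=C | intermediate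
20 | 2-[(2E)-4-hydroxy-4-methylpent-2-en-1-yl]-2-methylcyclohexane-1,3-dione | CC1(C/C=C/C(C)(C)O)C(=O)CCCC1=O | intermediate
21 | (2R,3R)-3-hydroxy-2-[(2E)-4-hydroxy-4-methylpent-2-en-1-yl]-2-methylcyclohexan-1-one | O=C1[C@](C)(C/C=C/C(C)(C)O)[C@H](O)CCC1 | intermediate
22 | (2R,3R)-2-methyl-3-(triethylsilyloxy)-2-[(2E)-4-methyl-4-(triethylsilyloxy)pent-2-en-1-yl]cyclohexan-1-one | O=C1[C@](C)(C/C=C/C(C)(C)O[Si](CC)(CC)CC)[C@H](O[Si](CC)(CC)CC)CCC1 | intermediate
23 | 6-methyl derivative of 22 (mixture of C6 epimers; C6 becomes sp2 in the same step) | O=C1[C@](C)(C/C=C/C(C)(C)O[Si](CC)(CC)CC)[C@H](O[Si](CC)(CC)CC)CCC1C | intermediate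
24 | (5R,6R)-2,6-dimethyl-5-(triethylsilyloxy)-6-[(2E)-4-methyl-4-(triethylsilyloxy)pent-2-en-1-yl]cyclohex-1-en-1-yl trifluoromethanesulfonate | CC1=C(OS(=O)(=O)C(F)(F)F)[C@](C)(C/C=C/C(C)(C)O[Si](CC)(CC)CC)[C@H](O[Si](CC)(CC)CC)CC1 | intermediate
25 | coupled ketone (name as in step 14) | CC1=C(CC[C@@H]2[C@@]3(C)CC[C@@H](O)C(C)(C)O[C@@H]3CCC2=O)[C@](C)(C/C=C/C(C)(C)O[Si](CC)(CC)CC)[C@H](O[Si](CC)(CC)CC)CC1 | intermediate
26 | bis(triethylsilyl) ether of the target (ring C secondary and side-chain tertiary oxygens silylated) | CC1=C(CC[C@@H]2[C@@]3(C)CC[C@@H](O)C(C)(C)O[C@@H]3CC[C@]2(C)O)[C@](C)(C/C=C/C(C)(C)O[Si](CC)(CC)CC)[C@H](O[Si](CC)(CC)CC)CC1 | intermediate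
27 | (3R,5aR,6R,7S,9aR)-6-{2-[(5R,6S)-5-hydroxy-6-[(2E)-4-hydroxy-4-methylpent-2-en-1-yl]-2,6-dimethylcyclohex-1-en-1-yl]ethyl}-2,2,5a,7-tetramethyldecahydro-1-benzoxepine-3,7-diol | CC1=C(CC[C@@H]2[C@@]3(C)CC[C@@H](O)C(C)(C)O[C@@H]3CC[C@]2(C)O)[C@](C)(C/C=C/C(C)(C)O)[C@H](O)CC1 | target

**Totals**
Total step count: 15. Longest linear sequence: 9 steps (steps 1–7, 14, 15).

**Steps most likely to fail**

Step 14. The enol triflate is tetrasubstituted and flanked by a quaternary carbon, so oxidative addition and radical capture may lose out to reduction or homocoupling of the iodide. The fallback leaves the radical manifold for a palladium-catalysed Negishi coupling. It sets out from 15: Me3SiCl and imidazole give the trimethylsilyl ether of the iodo ketone F1. Zinc insertion (Zn dust, LiCl, THF, 40 °C) gives the alkylzinc iodide F2. Coupling with 24 under Pd(OAc)2/SPhos gives the coupled trimethylsilyl ether F3, whose trimethylsilyl group is removed selectively with K2CO3 in MeOH. The sequence comes back to the route at 25.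

Step 6. A cyclic enol ether has not been used as terminator of an epoxonium cascade; direct attack on the internal epoxide or acid-induced loss of the enol ether could compete. The fallback uses the well-established furan terminator. It sets out from 9: 2-lithiofuran (furan, n-BuLi) is alkylated with 9 to the 2-alkylfuran diepoxide F4. BF3·OEt2 then triggers the same oxa-/carbacyclisation with furan C3 as nucleophile to give the furan-fused tricycle F5. Hydrogenation of the unsubstituted furan double bond (H2, 5% Rh on Al2O3, one equivalent) gives enol ether 13, and hydrolysis with dilute HCl comes back to the route at 14.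

Step 11. The free tertiary alcohol consumes borane, and the cis/trans ratio rests on a modest size difference between methyl and the pentenyl chain. The fallback replaces asymmetric reduction by kinetic resolution. It sets out from 20: NaBH4 (MeOH, −78 °C) gives the racemic hydroxy ketone F6, cis isomer separated by chromatography. Immobilised Candida antarctica lipase B with vinyl acetate acetylates only the 3R alcohol (Kazlauskas rule) to the (R)-acetate F7, which is separated and methanolysed (K2CO3, MeOH). The sequence comes back to the route at 21.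

**Further compounds**
F1 | step 14 | trimethylsilyl ether of iodo ketone 15 | ICC[C@@H]1[C@@]2(C)CC[C@@H](O[Si](C)(C)C)C(C)(C)O[C@@H]2CCC1=O
F2 | step 14 | alkylzinc iodide from F1 | I[Zn]CC[C@@H]1[C@@]2(C)CC[C@@H](O[Si](C)(C)C)C(C)(C)O[C@@H]2CCC1=O
F3 | step 14 | coupled trimethylsilyl ether (25 with C3–OSiMe3) | CC1=C(CC[C@@H]2[C@@]3(C)CC[C@@H](O[Si](C)(C)C)C(C)(C)O[C@@H]3CCC2=O)[C@](C)(C/C=C/C(C)(C)O[Si](CC)(CC)CC)[C@H](O[Si](CC)(CC)CC)CC1
F4 | step 6 | 2-alkylfuran diepoxide, 2-{2-[(2R,3R)-3-{2-[(2R)-3,3-dimethyloxiran-2-yl]ethyl}-3-methyloxiran-2-yl]ethyl}furan | o1cccc1CC[C@H]1O[C@]1(C)CC[C@H]1OC1(C)C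
F5 | step 6 | furan-fused tricycle (rings A/B with furan fused at C6–C7) | o1ccc2c1CC[C@H]1OC(C)(C)[C@H](O)CC[C@]21C
F6 | step 11 | racemic hydroxy ketone (racemate of 21, one enantiomer drawn) | O=C1[C@](C)(C/C=C/C(C)(C)O)[C@H](O)CCC1
F7 | step 11 | (R)-acetate of 21 | O=C1[C@](C)(C/C=C/C(C)(C)O)[C@H](OC(C)=O)CCC1
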